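Everything rests on the C4a–C8a ring-fusion bond, the edge shared by the piperidine ring (N1, C2, C3, C4, C4a, C8a) and the carbocycle (C4a, C5–C8, C8a). One thermal intramolecular Diels–Alder reaction forms this bond together with C5–C6, closes both rings and sets the all-cis hydrogens at C4a, C5 and C8a. Its precursor is monocyclic: an N-(buta-1,3-dienyl)oxazolidinone whose ring ties N1 to the future C2-methyl carbon and whose side arm carries the C3 acetate and a cis C4a=C5 alkene with the complete side chain. The ring lock makes C2 dictate C4a and C8a; the carbamate is later opened to N–H and CH3.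

Key step: step 9

Remark: decahydroquinoline numbering is used (N1, C2–C8a; side chain C1′–C8′; the C2-methyl carbon is C9); the target is the (2R,3R,4aS,5S,8aR,5′R) isomer; TBS = tert-butyldimethylsilyl; the six building blocks 1, 2, 6, 10, 21 and 22 are taken as commercial.

Step 1
Reactants: 1 pent-1-yne; 2 (2R)-2-propyloxirane
Product: 3 (4R)-dec-6-yn-4-ol
Conditions: n-BuLi, THF, −78 °C; BF3·OEt2; then 2, −78 °C
Reagents that add atoms: none
Why: BF3-mediated alkynylation of the terminal epoxide by the lithium acetylide occurs at the unsubstituted carbon, so the stereocenter of 2 is carried over unchanged as (R).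

Step 2
Reactants: 3 (4R)-dec-6-yn-4-ol
Product: 4 (4R)-dec-9-yn-4-ol
Conditions: KH, H2N(CH2)3NH2 (gives KNH(CH2)3NH2), 0 °C → rt; then H2O
Reagents that add atoms: none
Why: The alkyne zipper isomerisation walks the triple bond to the chain end, driven by formation of the terminal acetylide, and cannot pass or epimerise the alkoxide-bearing C4.

Step 3
Reactants: 4 (4R)-dec-9-yn-4-ol
Product: 5 tert-butyl[(4R)-dec-9-yn-4-yloxy]dimethylsilane
Conditions: TBSCl, imidazole, DMF, rt
Reagents that add atoms: tert-butyldimethylsilyl chloride, CC(C)(C)[Si](C)(C)Cl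
Why: Imidazole-promoted silyl ether formation masks the future C5′ oxygen until the last step.

Step 4
Reactants: 5 tert-butyl[(4R)-dec-9-yn-4-yloxy]dimethylsilane; 6 4-chlorobut-2-yn-1-ol
Product: 7 (11R)-11-(TBS-oxy)tetradeca-2,5-diyn-1-ol
Conditions: CuI, NaI, Cs2CO3, DMF, rt
Reagents that add atoms: none
Why: Copper-mediated SN2 coupling of the terminal alkyne with the propargylic chloride gives the skipped diyne without touching the free alcohol.

Step 5
Reactants: 7 (11R)-11-(TBS-oxy)tetradeca-2,5-diyn-1-ol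
Product: 8 (2Z,5Z,11R)-11-(TBS-oxy)tetradeca-2,5-dien-1-ol
Conditions: H2 (1 atm), Pd/CaCO3–Pb(OAc)2 (Lindlar catalyst), quinoline, EtOAc, rt
Reagents that add atoms: none
Why: Lindlar semi-hydrogenation adds hydrogen syn to both alkynes, so both alkenes, including the future C4a=C5 dienophile, are formed as Z.

Step 6
Reactants: 8 (2Z,5Z,11R)-11-(TBS-oxy)tetradeca-2,5-dien-1-ol
Product: 9 [(2S,3R)-3-[(2Z,8R)-8-(TBS-oxy)undec-2-en-1-yl]oxiran-2-yl]methanol
Conditions: Ti(OiPr)4 (0.2 equiv), L-(+)-diethyl tartrate (0.25 equiv), t-BuOOH, 4 Å MS, CH2Cl2, −20 °C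
Reagents that add atoms: tert-butyl hydroperoxide, CC(C)(C)OO
Why: Sharpless asymmetric epoxidation epoxidises only the allylic alkene, and the L-(+)-tartrate ligand directs oxygen to the face that gives the (2S,3R)-cis-epoxide, which fixes the future C2 and C3.

Step 7
Reactants: 9 [(2S,3R)-3-[(2Z,8R)-8-(TBS-oxy)undec-2-en-1-yl]oxiran-2-yl]methanol; 10 (2E)-penta-2,4-dienoic acid
Product: 13 N-[(1E)-buta-1,3-dienyl]carbamate of epoxy alcohol 9, via (2E)-penta-2,4-dienoyl azide 11 (not isolated), via (1E)-1-isocyanatobuta-1,3-diene 12 (not isolated)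
Conditions: 10, (PhO)2P(O)N3, Et3N, toluene, 0 °C → rt; 85 °C; then 9, BHT (cat.), 85 °C
Reagents that add atoms: diphenylphosphoryl azide, [N-]=[N+]=NP(=O)(Oc1ccccc1)Oc1ccccc1
Why: Curtius rearrangement of the dienoyl azide gives the (E)-dienyl isocyanate with retention of alkene geometry, and the primary alcohol of 9 adds to it under neutral conditions that spare the epoxide.

Step 8
Reactants: 13 N-[(1E)-buta-1,3-dienyl]carbamate of epoxy alcohol 9
Product: 15 (1R,3Z,9R)-1-[(4R)-3-[(1E)-buta-1,3-dienyl]-2-oxo-1,3-oxazolidin-4-yl]-9-(TBS-oxy)dodec-3-en-1-yl acetate, via hydroxy oxazolidinone 14 (not isolated)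
Conditions: t-BuOK (0.2 equiv), THF, −20 → 0 °C; then Ac2O, pyridine, DMAP, 0 °C → rt
Reagents that add atoms: acetic anhydride, CC(=O)OC(C)=O
Why: Base-induced 5-exo-tet opening of the epoxide by the carbamate nitrogen (intramolecular aminolysis of an epoxy alcohol carbamate) occurs at C2 with inversion, giving the threo amino alcohol with (R) at C2 and unchanged (R) at C3, while the catalytic base and immediate acetylation keep the carbamate carbonyl from migrating to the new secondary oxygen.

Step 9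
Reactants: 15 (1R,3Z,9R)-1-[(4R)-3-[(1E)-buta-1,3-dienyl]-2-oxo-1,3-oxazolidin-4-yl]-9-(TBS-oxy)dodec-3-en-1-yl acetate
Product: 16 (2R,3R,4aS,5S,8aR)-3-acetoxy-5-[(5R)-5-(TBS-oxy)octyl]-cis-1,2,3,4,4a,5,6,8a-octahydroquinoline with N1 and C9 joined as the cyclic carbamate N1–C(=O)–O–C9H2
Conditions: toluene (0.005 M), BHT (cat.), degassed, sealed silylated glass tube, 200 °C
Reagents that add atoms: none
Why: A thermal, concerted but asynchronous suprafacial [4+2] cycloaddition joins the (E)-N-dienyl carbamate (C8a=C8–C7=C6) to the tethered cis C4a=C5 alkene, forming C4a–C8a and C5–C6 in one event. The closest known reaction type is the type 1 intramolecular Diels–Alder reaction of N-acyl-1-amino-1,3-dienes with unactivated alkenes, which gives cis-octahydroquinolines near 200 °C. Ring A (piperidine) closes through the four-atom tether N1–C2–C3–C4 by the C4a–C8a bond with the tether endo in a chair-like six-membered array, and ring B (carbocycle) is the cycloaddition ring, closed by C4a–C8a plus C5–C6. C8a and C4a are controlled by C2 through the oxazolidinone: the ring holds C9 in the carbamate plane and C3 out of it, so the dienophile reaches only one diene face, and the diene reacts from the N1–C8a rotamer with C8 syn to C2 and H8a toward the C=O (the other rotamer clashes with the carbonyl oxygen), which puts C8 trans to C9 and H8a cis to H4a, while C5 follows from the cis alkene geometry (H5 cis to H4a). The step needs endo (cis-fusion) over exo selectivity and this rotamer over the other; both are secured by the same lock, because an exo tether is reachable only from the disfavoured rotamer, whereas an acyclic carbamate would place the C2 substituent axial and lead to the C2-epimeric series. No second alkene competes, the acetate keeps the C3 oxygen from transcarbamoylation, and the high temperature is the price of the unactivated dienophile.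

Step 10
Reactants: 16 cycloadduct (cyclic carbamate acetate)
Product: 18 tert-butyl (2R,3R,4aS,5S,8aR)-3-hydroxy-2-(hydroxymethyl)-5-[(5R)-5-(TBS-oxy)octyl]-3,4,4a,5,6,8a-hexahydroquinoline-1(2H)-carboxylate, via amino diol 17 (not isolated)
Conditions: KOH, EtOH/H2O (4:1), 85 °C; then NaHCO3 (to pH 9), Boc2O, THF, 40 °C
Reagents that add atoms: di-tert-butyl dicarbonate, CC(C)(C)OC(=O)OC(=O)OC(C)(C)C
Why: Saponification cleaves the acetate and the cyclic carbamate (loss of carbonate), and the liberated secondary amine is acylated chemoselectively by Boc2O in the presence of the two alcohols.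

Step 11
Reactants: 18 N-Boc diol
Product: 19 tert-butyl (2S,3R,4aS,5S,8aR)-3-hydroxy-2-(iodomethyl)-5-[(5R)-5-(TBS-oxy)octyl]-3,4,4a,5,6,8a-hexahydroquinoline-1(2H)-carboxylate
Conditions: I2, PPh3, imidazole, CH2Cl2, 0 °C → rt
Reagents that add atoms: iodine, II
Why: Appel iodination converts the unhindered primary alcohol selectively, the axial secondary alcohol at C3 reacting much more slowly (the descriptor at C2 changes only by priority).

Step 12
Reactants: 19 N-Boc iodide
Product: 20 tert-butyl (2R,3R,4aS,5S,8aR)-3-hydroxy-2-methyl-5-[(5R)-5-(TBS-oxy)octyl]octahydroquinoline-1(2H)-carboxylate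
Conditions: H2 (1 atm), Pd/C, Et3N, EtOAc, rt
Reagents that add atoms: none
Why: Catalytic hydrogenation saturates the C7=C8 alkene and hydrogenolyses the primary C–I bond (base-buffered dehalogenation), turning C9 into the C2 methyl group without touching a stereocenter.

Step 13
Reactants: 21 (2E)-hex-2-enal; 22 malonic acid
Product: 23 (2E,4E)-octa-2,4-dienoic acid
Conditions: pyridine, piperidine (cat.), 90 °C
Reagents that add atoms: none
Why: Doebner–Knoevenagel condensation with decarboxylation gives the thermodynamically favoured (2E,4E)-dienoic acid.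

Step 14
Reactants: 20 N-Boc alcohol; 23 (2E,4E)-octa-2,4-dienoic acid
Product: 25 tert-butyl (2R,3R,4aS,5S,8aR)-2-methyl-3-[(2E,4E)-octa-2,4-dienoyloxy]-5-[(5R)-5-(TBS-oxy)octyl]octahydroquinoline-1(2H)-carboxylate, via mixed anhydride 24 (not isolated)
Conditions: 23, 2,4,6-Cl3C6H2COCl, Et3N, THF, rt; then 20, DMAP, toluene, 60 °C
Reagents that add atoms: 2,4,6-trichlorobenzoyl chloride, O=C(Cl)c1c(Cl)cc(Cl)cc1Cl (its atoms end in intermediate 24, not in 25)
Why: Yamaguchi esterification acylates the hindered axial C3 alcohol through the mixed anhydride and DMAP, with retention at C3 and without isomerising the dienoate.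

Step 15
Reactants: 25 N-Boc TBS-protected ester
Product: 26 (2R,3R,4aS,5S,8aR)-5-[(5R)-5-hydroxyoctyl]-2-methyldecahydroquinolin-3-yl (2E,4E)-octa-2,4-dienoate (target)
Conditions: TFA/H2O (9:1), CH2Cl2, 0 °C → rt; aq. NaHCO3
Reagents that add atoms: none
Why: Aqueous trifluoroacetic acid removes the Boc group (acidolysis to 2-methylpropene and CO2) and the silyl ether in one operation, and the protonated amine cannot attack the neighbouring ester.

Compound list
1 | pent-1-yne | CCCC#C | starting material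
2 | (2R)-2-propyloxirane | CCC[C@@H]1CO1 | starting material
3 | (4R)-dec-6-yn-4-ol | CCCC#CC[C@H](O)CCC | intermediate
4 | (4R)-dec-9-yn-4-ol | C#CCCCC[C@H](O)CCC | intermediate
5 | tert-butyl[(4R)-dec-9-yn-4-yloxy]dimethylsilane | C#CCCCC[C@H](O[Si](C)(C)C(C)(C)C)CCC | intermediate
6 | 4-chlorobut-2-yn-1-ol | OCC#CCCl | starting material
7 | (11R)-11-[(tert-butyldimethylsilyl)oxy]tetradeca-2,5-diyn-1-ol | OCC#CCC#CCCCC[C@H](O[Si](C)(C)C(C)(C)C)CCC | intermediate
8 | (2Z,5Z,11R)-11-[(tert-butyldimethylsilyl)oxy]tetradeca-2,5-dien-1-ol | OC/C=C\C/C=C\CCCC[C@H](O[Si](C)(C)C(C)(C)C)CCC | intermediate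
9 | [(2S,3R)-3-[(2Z,8R)-8-[(tert-butyldimethylsilyl)oxy]undec-2-en-1-yl]oxiran-2-yl]methanol | OC[C@@H]1O[C@@H]1C/C=C\CCCC[C@H](O[Si](C)(C)C(C)(C)C)CCC | intermediate
10 | (2E)-penta-2,4-dienoic acid | C=C/C=C/C(=O)O | starting material
11 | (2E)-penta-2,4-dienoyl azide | C=C/C=C/C(=O)N=[N+]=[N-] | intermediate (not isolated)
12 | (1E)-1-isocyanatobuta-1,3-diene | C=C/C=C/N=C=O | intermediate (not isolated)
13 | [(2S,3R)-3-[(2Z,8R)-8-[(tert-butyldimethylsilyl)oxy]undec-2-en-1-yl]oxiran-2-yl]methyl N-[(1E)-buta-1,3-dien-1-yl]carbamate | C=C/C=C/NC(=O)OC[C@@H]1O[C@@H]1C/C=C\CCCC[C@H](O[Si](C)(C)C(C)(C)C)CCC | intermediate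
14 | (4R)-3-[(1E)-buta-1,3-dien-1-yl]-4-[(1R,3Z,9R)-9-[(tert-butyldimethylsilyl)oxy]-1-hydroxydodec-3-en-1-yl]-1,3-oxazolidin-2-one | C=C/C=C/N1C(=O)OC[C@@H]1[C@H](O)C/C=C\CCCC[C@H](O[Si](C)(C)C(C)(C)C)CCC | intermediate (not isolated)
15 | (1R,3Z,9R)-1-[(4R)-3-[(1E)-buta-1,3-dien-1-yl]-2-oxo-1,3-oxazolidin-4-yl]-9-[(tert-butyldimethylsilyl)oxy]dodec-3-en-1-yl acetate | C=C/C=C/N1C(=O)OC[C@@H]1[C@H](OC(C)=O)C/C=C\CCCC[C@H](O[Si](C)(C)C(C)(C)C)CCC | intermediate
16 | cycloadduct: (2R,3R,4aS,5S,8aR)-3-acetoxy-5-[(5R)-5-[(tert-butyldimethylsilyl)oxy]octyl]-cis-1,2,3,4,4a,5,6,8a-octahydroquinoline, N1 and C9 joined as cyclic carbamate (oxazolidinone fused at N1–C2; H4a, H5, H8a cis) | CC(=O)O[C@@H]1C[C@H]2[C@@H](CCCC[C@H](O[Si](C)(C)C(C)(C)C)CCC)CC=C[C@H]2N3C(=O)OC[C@H]13 | intermediate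
17 | (2R,3R,4aS,5S,8aR)-2-(hydroxymethyl)-5-[(5R)-5-[(tert-butyldimethylsilyl)oxy]octyl]-1,2,3,4,4a,5,6,8a-octahydroquinolin-3-ol | O[C@@H]1C[C@H]2[C@@H](CCCC[C@H](O[Si](C)(C)C(C)(C)C)CCC)CC=C[C@H]2N[C@@H]1CO | intermediate (not isolated)
18 | tert-butyl (2R,3R,4aS,5S,8aR)-3-hydroxy-2-(hydroxymethyl)-5-[(5R)-5-[(tert-butyldimethylsilyl)oxy]octyl]-3,4,4a,5,6,8a-hexahydroquinoline-1(2H)-carboxylate | O[C@@H]1C[C@H]2[C@@H](CCCC[C@H](O[Si](C)(C)C(C)(C)C)CCC)CC=C[C@H]2N(C(=O)OC(C)(C)C)[C@@H]1CO | intermediate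
19 | tert-butyl (2S,3R,4aS,5S,8aR)-3-hydroxy-2-(iodomethyl)-5-[(5R)-5-[(tert-butyldimethylsilyl)oxy]octyl]-3,4,4a,5,6,8a-hexahydroquinoline-1(2H)-carboxylate | O[C@@H]1C[C@H]2[C@@H](CCCC[C@H](O[Si](C)(C)C(C)(C)C)CCC)CC=C[C@H]2N(C(=O)OC(C)(C)C)[C@@H]1CI | intermediate
20 | tert-butyl (2R,3R,4aS,5S,8aR)-3-hydroxy-2-methyl-5-[(5R)-5-[(tert-butyldimethylsilyl)oxy]octyl]octahydroquinoline-1(2H)-carboxylate | O[C@@H]1C[C@H]2[C@@H](CCCC[C@H](O[Si](C)(C)C(C)(C)C)CCC)CCC[C@H]2N(C(=O)OC(C)(C)C)[C@@H]1C | intermediate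
21 | (2E)-hex-2-enal | CCC/C=C/C=O | starting material
22 | malonic acid | OC(=O)CC(=O)O | starting material
23 | (2E,4E)-octa-2,4-dienoic acid | CCC/C=C/C=C/C(=O)O | intermediate
24 | (2E,4E)-octa-2,4-dienoic 2,4,6-trichlorobenzoic anhydride | CCC/C=C/C=C/C(=O)OC(=O)c1c(Cl)cc(Cl)cc1Cl | intermediate (not isolated)
25 | tert-butyl (2R,3R,4aS,5S,8aR)-2-methyl-3-[(2E,4E)-octa-2,4-dienoyloxy]-5-[(5R)-5-[(tert-butyldimethylsilyl)oxy]octyl]octahydroquinoline-1(2H)-carboxylate | CCC/C=C/C=C/C(=O)O[C@@H]1C[C@H]2[C@@H](CCCC[C@H](O[Si](C)(C)C(C)(C)C)CCC)CCC[C@H]2N(C(=O)OC(C)(C)C)[C@@H]1C | intermediate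
26 | (2R,3R,4aS,5S,8aR)-5-[(5R)-5-hydroxyoctyl]-2-methyldecahydroquinolin-3-yl (2E,4E)-octa-2,4-dienoate | CCC/C=C/C=C/C(=O)O[C@@H]1C[C@H]2[C@@H](CCCC[C@H](O)CCC)CCC[C@H]2N[C@@H]1C | target

Total step count: 15. Longest linear sequence: 14 (steps 1–12, 14 and 15; step 13 is a one-step side branch).

Steps most likely to fail

Step 9. The cycloaddition of the unactivated cis-alkene may be slower than oligomerisation or thermal decay of the amido diene, or part of the material may react through the minor N1–C8a rotamer and erode the ring-fusion selectivity. The fallback goes from 15 to 16 without a new compound, by a rhodium-catalysed diene–ene cyclisation ([Rh(C10H8)(cod)]SbF6, 1,2-dichloroethane, 40–70 °C). It runs through oxidative coupling to a rhodacycle and reductive elimination instead of a pericyclic transition state, operates on unactivated tethered alkenes well below 100 °C, and should transfer the cis-alkene geometry to C4a/C5 in the same suprafacial sense under the same C2 lock. This is the weakest of the three fallbacks, because internal cis-alkenes and amido dienes are at the edge of that reaction's known scope.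

Step 8. The carbamate carbonyl may transfer from O9 to the newly freed O3 (base-induced acyl migration to the isomeric 4,5-disubstituted oxazolidinone), or the ambident dienyl carbamate anion may react through carbon. The fallback sets out from 9 and returns at 15. Trichloroacetyl isocyanate (CH2Cl2, 0 °C) gives the N-(trichloroacetyl)carbamate F1. K2CO3 in methanol removes the trichloroacetyl group to give the primary carbamate F2. NaH in THF closes the ring at C2 with inversion to the N–H oxazolidinone alcohol F3, in which the acidic ring N–H quenches the alkoxide at once. Ac2O/pyridine gives the acetate F4. Acid-catalysed condensation of F4 with (E)-but-2-enal (camphorsulfonic acid, toluene, removal of water) installs the N-dienyl group late and gives 15.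

Step 11. The Boc carbonyl may attack the activated CH2 as a neighbouring group (loss of the tert-butyl group, re-forming the cyclic carbamate), and the iodide may be lost on storage. The fallback sets out from 18 and returns at 20, and avoids any electrophilic CH2–X. 1,1′-Thiocarbonyldiimidazole acylates the primary alcohol to the imidazolyl thionocarbonate F5. Bu3SnH, AIBN, toluene, 110 °C (Barton–McCombie deoxygenation) gives the C2-methyl hexahydroquinoline F6. H2, Pd/C, EtOAc then saturates C7=C8 and gives 20.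

Further compounds
F0 | step 9 | none | none
F1 | step 8 | [(2S,3R)-3-[(2Z,8R)-8-[(tert-butyldimethylsilyl)oxy]undec-2-en-1-yl]oxiran-2-yl]methyl N-(trichloroacetyl)carbamate | O=C(NC(=O)C(Cl)(Cl)Cl)OC[C@@H]1O[C@@H]1C/C=C\CCCC[C@H](O[Si](C)(C)C(C)(C)C)CCC
F2 | step 8 | [(2S,3R)-3-[(2Z,8R)-8-[(tert-butyldimethylsilyl)oxy]undec-2-en-1-yl]oxiran-2-yl]methyl carbamate | NC(=O)OC[C@@H]1O[C@@H]1C/C=C\CCCC[C@H](O[Si](C)(C)C(C)(C)C)CCC
F3 | step 8 | (4R)-4-[(1R,3Z,9R)-9-[(tert-butyldimethylsilyl)oxy]-1-hydroxydodec-3-en-1-yl]-1,3-oxazolidin-2-one | N1C(=O)OC[C@@H]1[C@H](O)C/C=C\CCCC[C@H](O[Si](C)(C)C(C)(C)C)CCC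
F4 | step 8 | (1R,3Z,9R)-9-[(tert-butyldimethylsilyl)oxy]-1-[(4R)-2-oxo-1,3-oxazolidin-4-yl]dodec-3-en-1-yl acetate | N1C(=O)OC[C@@H]1[C@H](OC(C)=O)C/C=C\CCCC[C@H](O[Si](C)(C)C(C)(C)C)CCC
F5 | step 11 | tert-butyl (2R,3R,4aS,5S,8aR)-3-hydroxy-2-[(imidazol-1-ylcarbonothioyl)oxymethyl]-5-[(5R)-5-[(tert-butyldimethylsilyl)oxy]octyl]-3,4,4a,5,6,8a-hexahydroquinoline-1(2H)-carboxylate | O[C@@H]1C[C@H]2[C@@H](CCCC[C@H](O[Si](C)(C)C(C)(C)C)CCC)CC=C[C@H]2N(C(=O)OC(C)(C)C)[C@@H]1COC(=S)n1ccnc1
F6 | step 11 | tert-butyl (2R,3R,4aS,5S,8aR)-3-hydroxy-2-methyl-5-[(5R)-5-[(tert-butyldimethylsilyl)oxy]octyl]-3,4,4a,5,6,8a-hexahydroquinoline-1(2H)-carboxylate | O[C@@H]1C[C@H]2[C@@H](CCCC[C@H](O[Si](C)(C)C(C)(C)C)CCC)CC=C[C@H]2N(C(=O)OC(C)(C)C)[C@@H]1C
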